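- In a one-step world, J + Z → X with equal charges, [J] and [Z] fall together, so the rate is k times [J] squared, and this integrates in closed form: the reciprocal of the fraction of J left, less one, equals k times the starting [J] times the time.

| flask | J | Z | remark | time |
|---|---|---|---|---|
| spring | 0.17 M | 1 equiv | run made earlier |  |
| autumn | 0.38 M | 1 equiv | run made earlier |  |
| summer | 0.25 M | 1.5 equiv | run made earlier |  |
| flask | 0.25 M | 1.00 equiv |  | 2.5 d |

| run | time / d | J / % | X / % |
|---|---|---|---|
| spring | 0.625 | 67.8 | 21.2 |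
| spring | 1.25 | 48.5 | 23.7 |
| spring | 2.08 | 35.0 | 20.6 |
| spring | 2.50 | 30.7 | 18.4 |
| autumn | 0.625 | 45.5 | 25.9 |
| autumn | 1.25 | 27.5 | 22.1 |
| autumn | 2.08 | 18.6 | 16.8 |
| autumn | 2.50 | 15.6 | 14.5 |
| summer | 0.208 | 72.7 | 20.5 |
| summer | 0.500 | 49.3 | 27.0 |
| summer | 1.04 | 25.4 | 23.3 |
| summer | 2.50 | 6.6 | 10.8 |

(readings scatter by 0.3 percentage points)

- the numbers in the tables scatter with a standard deviation of 0.3 percentage points

- how much J there is at 2.5 d, in percent of the J charged
- how much X there is at 2.5 d, in percent of the J charged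
- how much E there is at 2.5 d, in percent of the J charged
- how much G there is at 2.5 d, in percent of the J charged

- Autumn's reading of 27.5% J at 1.25 d turns that line round into the dose constant K, an apparent second-order rate constant: the reciprocal of the fraction left, less one, per starting [J] and per time, here 5.55 L mol⁻¹ d⁻¹.
- Spring, at another [J], reads 5.31 L mol⁻¹ d⁻¹ at 2.50 d but 4.47 L mol⁻¹ d⁻¹ at 0.625 d, so K is a reading that creeps upward along a run, not a true constant.
- Now the opposite outcome: for this flask to keep a fraction 0.5 of its J at 2.5 d, K would have to be 1.60 L mol⁻¹ d⁻¹, whereas the reading stands 3.47 times higher, so we reckon J at 22.4%.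
- The forecast, holding that “J and X depend almost only on concentration × time at 1 equiv”, gives J 22.5%, X 19.3%, E 21.5% and G 5%.
- The flask gives J 22.4%, X 16.6%, E 4.82% and G 2.34%, so E lies 17 points below the forecast.

    J + Z → X (k = 0.180 L mol⁻¹ h⁻¹)
    Z + X → E (k = 0.250 L mol⁻¹ h⁻¹)
    Z + E → G (k = 0.0990 L mol⁻¹ h⁻¹)
    X → Q (k = 0.0120 h⁻¹)
    J + E → D (k = 0.650 L mol⁻¹ h⁻¹)

- Beside that E, the flask holds D at 39.2% of the J charged at 2.50 d, a percentage in which each D counts as two. The flask's own J returns K as 5.56 L mol⁻¹ d⁻¹, and carried to the neighbour charged with 0.15 M of J, at the same equivalents and time, that value gives 32.4% J, where the neighbour holds 33.7%.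

(The readings stem from a simulated flask with made-up constants; noise was put on by code.)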